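One charge-time is 20.8 min on the last reading of the north-west run, and 19.7 min on that of the south-west run: it is the reciprocal of the E + D rate constant times the E charge.

in all of them: E 20 mM
- south-west: D 17 mM; run made earlier
- north-west: D 56 mM; run made earlier
- Tuesday's: D 14.0 mM; time 50 min
- Saturday's: D 42.0 mM; time 50 min

| run | time / min | G / % | L / % | Q / % | E / % | J / % |
|---|---|---|---|---|---|---|
| south-west | 2.00 | 0 | 2.9 | 4.0 | 93.0 | 1.1 |
| south-west | 3.00 | 0.4 | 4.2 | 6.8 | 89.3 | 0.5 |
| south-west | 6.00 | 0.2 | 7.6 | 11.3 | 80.9 | 0.5 |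
| south-west | 10.0 | 0.9 | 9.6 | 15.4 | 71.8 | 1.4 |
| south-west | 15.0 | 0.6 | 12.2 | 21.8 | 62.8 | 2.4 |
| south-west | 25.0 | 3.7 | 13.4 | 27.7 | 50.4 | 4.5 |
| north-west | 1.50 | 0.3 | 6.7 | 9.7 | 82.5 | 0.3 |
| north-west | 5.00 | 0.3 | 17.2 | 26.3 | 55.2 | 2.3 |
| north-west | 8.00 | 1.8 | 21.3 | 34.9 | 39.9 | 1.3 |
| north-west | 15.0 | 1.8 | 25.8 | 45.7 | 17.9 | 5.7 |
| north-west | 20.0 | 3.6 | 25.6 | 50.8 | 12.2 | 9.2 |
| north-west | 25.0 | 3.4 | 24.9 | 52.7 | 7.7 | 10.0 |

(readings scatter by 0.5 percentage points)

- which of these there is most of at the end, counted by the E in it, Tuesday's (Q / L / E / G / J)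
- which of these there is most of at the end, counted by the E in it, Saturday's (Q / L / E / G / J)
- the largest of these amounts at the end, in percent of the E charged, Tuesday's
- the largest of these amounts at the end, in percent of the E charged, Saturday's

- a species is counted by the E in it: one G counts as two
- the analysis behind the earlier runs scatters by 0.5 percentage points, standard deviation
- a reading or a percentage of L counts all its forms, free or not

1. Take r as the D charge in fractions of the E charge and a as r less 1. With E and D used one for one, the fraction of E left after time t is x = a / (r·exp(a·t/τ) − 1), where τ is the charge-time.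

2. In Tuesday's flask D is the limiting reagent. When you come, at 2.40 charge-times, I expect E at 45.5 %.

3. Q took 0.571 of the E used in the north-west run, so I expect Q at 31.1 % in Tuesday's flask, less than E.

4. In Saturday's flask I expect E at 3.85 % and Q at 54.9 %, so Q leads.

5. Add no D to Tuesday's flask before you read it: my reckoning for it is made on its charge as it stands.

The forecast says E at 44.5 % for Tuesday's flask and Q at 55 % for Saturday's, holding that “Q is a stable parallel product”. Its Tuesday's figure stands a little below mine.

Tuesday's flask gives E at 43.2 %. Saturday's flask gives Q at 55.2 %.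

    X ⇌ L, rate k1*(cs1 - [L]) while solid is left; crystals form when [L] > cs1 (solubility = 8.30 mM, k = 0.0120 /s)
    E + D → Z (k = 1.90 × 10⁻⁴ /M/s)
    E + L → G (k = 0.00930 /M/s)
    E + D → Q (k = 0.0230 /M/s)
    E + D → L (k = 0.0160 /M/s)
    L ⇌ J (K = 1.10, k = 4.10 × 10⁻⁴ /s)

Tuesday's flask read at 2.0 h is 5.77 charge-times old, and there I reckon E at 34.2 % and Q at 37.5 %. The flask holds less E than that, at 29.2 %. Its G stands at 11.9 %, and since each G counts two, 5.95 % of that is E taken up without D. The order has turned there: Q stands at 38.0 %, ahead of E.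

(The earlier runs and the new flask come from a simulation from invented constants.)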